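The numbers in the tables were computed for an exercise; the scatter is artificial.

If Z and L are put together again, the reading to watch is the height at which D stops climbing, and the runs so far say where that height lies.

| flask | Z | L | remark | time |
|---|---|---|---|---|
| gamma | 0.30 M | 0.70 equiv | run made earlier |  |
| zeta | 0.30 M | 6.2 equiv | run made earlier |  |
| north-east | 0.30 M | 0.500 equiv |  | 6.0 h |
| south-east | 0.30 M | 4.00 equiv |  | 6.0 h |
| south-west | 0.30 M | 1.20 equiv |  | 6.0 h |

| run | time / h | D / % |
|---|---|---|
| gamma | 0.500 | 6.8 |
| gamma | 1.00 | 8.3 |
| gamma | 2.50 | 15.4 |
| gamma | 6.00 | 14.2 |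
| zeta | 1.50 | 52.0 |
| zeta | 3.00 | 49.1 |
| zeta | 5.00 | 38.7 |
| zeta | 6.00 | 31.2 |

(standard deviation of a reading: 1 percentage point)



1. which of these holds the largest part of the Z at the end of north-east (D / X / Z)
2. which of these holds the largest part of the Z at the end of south-east (D / X / Z)
3. which of these holds the largest part of the Z at the end of south-west (D / X / Z)
4. D at the end of south-west, in percent of the Z charged

Read downwards, the gamma table climbs from 6.8 % at 0.500 h to 15.4 % at 2.50 h and then stands, for the reading at 6.00 h, 14.2 %, lies 1.2 percentage points lower, which is about the scatter of 1 point. The zeta table starts at 52.0 % at 1.50 h and falls to 31.2 % at 6.00 h, so D is an intermediate that is used up while it is made, and gamma's flat stretch reads as a balance (a steady state) rather than an end. Column against column at 6.00 h, zeta holds about twice the D of gamma on 8.86 times the L, so a proportion to L cannot be stretched as far as zeta.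

South-west, however, stands near gamma. The two level readings of gamma average 14.8 %, and dividing by the charge gives the standing yield on L, s, the D standing per L charged, as a reading s = 0.211. Taking gamma's level as the large term, and assuming proportion over this short step, the extra 0.500 of L in south-west adds a correction of 11 points, so the reckoning made here puts D at 25.4 % at the end of south-west.

The forecast, resting on “a loss of D that is roughly independent of L”, named Z, X and Z as the largest holders in north-east, south-east and south-west, and put D in south-west at 22 %, between 17 % and 28 %, lower than this reckoning.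

The largest holders turn out to be Z in north-east, D in south-east and Z in south-west.

    D + L ⇌ Q + X (K = 1.20, k = 2.40 × 10⁻⁵ L mol⁻¹ s⁻¹)
    Z + L ⇌ Q + D (K = 0.690, k = 1.80 × 10⁻⁴ L mol⁻¹ s⁻¹)
    Z + D → J (k = 2.40 × 10⁻⁴ L mol⁻¹ s⁻¹)
    L ⇌ E (K = 0.250, k = 2.50 × 10⁻⁴ s⁻¹)

D in south-west ends at 23.0 %, which is 2.4 points under the reckoning made here. South-west holds D at 23.4 % after 3.00 h and 23.0 % after 6.00 h, yet this is no level, for at the later time D is made at 0.636 of the rate at which it is used up, each step taken net, so D in south-west is falling there. Its own yield on L comes to 0.192 against s = 0.211. In a neighbouring flask, the same as south-west but with 0.720 equiv of L, s gives 15.2 %, and that flask ends with D at 16.1 %.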